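**Plan**

1. Retrosynthesis (oxolane numbering O1, C2–C5 for the target; chain numbering C1 = CH2Cl to C8 = CHBr for the open precursor): the O1–C2 bond and the C3–Cl bond are cut together, which leads to the acyclic bromohydrin dienol 11. Behind it are cut, in this order: the tertiary C–Br bond (bromide opening of an epoxide), C1–Cl (Appel), the epoxide (Sharpless), the C3–C4 chain bond (alkenylalane plus allylic chloride) and C8–Br (hydrozirconation–bromination).
2. Feature that allows the key event: in the oxolane, O1 and the chlorine on C3 are vicinal, with the C2 methyl trans and the C2 bromovinyl group cis to chlorine. C2 is fully substituted and allylic, and the carbinol carbon C5 lies three atoms from C2. This is the pattern left by an anti, Markovnikov 5-endo chloroetherification of a (Z)-trisubstituted alkene by a homoallylic alcohol.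
3. Forward: (Z)-3-methylpent-2-en-4-yn-1-ol supplies chain C4–C8 with the (Z)-alkene, and propargyl alcohol plus a methyl group from Me3Al supplies C1–C3. Epoxidation, chlorination and bromide opening follow, and the only ring, the oxolane, is closed last.
4. Stereochemistry: the Sharpless epoxidation sets both side-chain centres (the bromine-bearing carbon by inversion in the bromide opening, the carbinol carbon unchanged). In the ring closure, anti addition to the (Z)-alkene fixes C2 relative to C3, and the carbinol centre directs the face of chlorenium delivery, giving the all-cis arrangement of side chain, chlorine and bromovinyl group.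

Key step: step 7

Remark: (Z)-3-methylpent-2-en-4-yn-1-ol (the cis isomer of the commercial C6 enynol) and prop-2-yn-1-ol are taken as the starting materials.

**Step 1**
Reactants: 1 (Z)-3-methylpent-2-en-4-yn-1-ol
Product: 3 (2Z,4E)-5-bromo-3-methylpenta-2,4-dien-1-ol, via alkenylzirconocene alkoxide 2 (not isolated)
Conditions: Cp2Zr(H)Cl (2.3 equiv), THF, 0 °C → rt; then NBS (1.1 equiv), 0 °C; dilute HCl work-up
Reagents that add atoms: N-bromosuccinimide, O=C1CCC(=O)N1Br
Why: Hydrozirconation of the terminal alkyne with Cp2Zr(H)Cl (the first equivalent is spent on the hydroxyl group) is a syn addition that places zirconium on the terminal carbon, and bromodezirconation with NBS goes with retention, so the (E)-bromoalkene should form while the hindered (Z)-trisubstituted alkene is left alone.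

**Step 2**
Reactants: 3 (2Z,4E)-5-bromo-3-methylpenta-2,4-dien-1-ol
Product: 4 (1E,3Z)-1-bromo-5-chloro-3-methylpenta-1,3-diene
Conditions: NCS (1.2 equiv), Me2S (1.3 equiv), CH2Cl2, −20 °C; then 3, −20 → 0 °C
Reagents that add atoms: N-chlorosuccinimide, O=C1CCC(=O)N1Cl
Why: Corey–Kim chlorination (alkoxysulfonium salt, then SN2 displacement by chloride at the primary carbon) converts primary allylic alcohols into the chlorides under near-neutral conditions, without allylic transposition or Z to E isomerisation, as is known for nerol-type alcohols.

**Step 3**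
Reactants: 5 prop-2-yn-1-ol; 4 (1E,3Z)-1-bromo-5-chloro-3-methylpenta-1,3-diene
Product: 7 (2E,5Z,7E)-8-bromo-2,6-dimethylocta-2,5,7-trien-1-ol, via alkenylalane 6 (not isolated)
Conditions: 5, Me3Al (3.0 equiv), Cp2ZrCl2 (0.25 equiv), CH2Cl2, 0 °C → rt; then 4, Pd(PPh3)4 (5 mol%), THF, 0 °C → rt; dilute HCl work-up
Reagents that add atoms: trimethylaluminium, C[Al](C)C
Why: Negishi zirconium-catalysed methylalumination (syn addition, methyl to the internal carbon) sets the (E)-trisubstituted alkene, and the palladium-catalysed alkenylalane–allylic chloride coupling (Negishi 1,4-diene synthesis) should join the fragments at the unsubstituted allyl terminus with retention of all alkene geometries, because the allylic C–Cl bond adds to zerovalent palladium much faster than the alkenyl C–Br bond.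

**Step 4**
Reactants: 7 (2E,5Z,7E)-8-bromo-2,6-dimethylocta-2,5,7-trien-1-ol
Product: 8 [(2S,3S)-3-[(2Z,4E)-5-bromo-3-methylpenta-2,4-dien-1-yl]-2-methyloxiran-2-yl]methanol
Conditions: Ti(OiPr)4 (10 mol%), L-(+)-diethyl tartrate (12 mol%), t-BuOOH (2 equiv), 4 Å molecular sieves, CH2Cl2, −20 °C
Reagents that add atoms: tert-butyl hydroperoxide, CC(C)(C)OO
Why: Sharpless asymmetric epoxidation acts only on the allylic-alcohol alkene, and with L-(+)-tartrate the oxygen is delivered to the face that gives the (2S,3S)-epoxy alcohol, as with other (E)-2-methylalk-2-en-1-ols, so both stereocentres of the later bromohydrin are fixed here.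

**Step 5**
Reactants: 8 [(2S,3S)-3-[(2Z,4E)-5-bromo-3-methylpenta-2,4-dien-1-yl]-2-methyloxiran-2-yl]methanol
Product: 9 (2R,3S)-3-[(2Z,4E)-5-bromo-3-methylpenta-2,4-dien-1-yl]-2-(chloromethyl)-2-methyloxirane
Conditions: PPh3 (1.5 equiv), CCl4/CH2Cl2, NaHCO3, 40 °C
Reagents that add atoms: tetrachloromethane, ClC(Cl)(Cl)Cl
Why: Appel chlorination (alkoxyphosphonium ion, then SN2 by chloride at the primary carbon) under buffered neutral conditions should leave the epoxide and its two stereocentres untouched, as is known for 2,3-epoxy alcohols; the descriptor at C2 changes only because of the priority rules.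

**Step 6**
Reactants: 9 (2R,3S)-3-[(2Z,4E)-5-bromo-3-methylpenta-2,4-dien-1-yl]-2-(chloromethyl)-2-methyloxirane
Product: 11 (2S,3S,5Z,7E)-2,8-dibromo-1-chloro-2,6-dimethylocta-5,7-dien-3-ol, via bromomagnesium alkoxide 10 (not isolated)
Conditions: MgBr2·OEt2 (2 equiv), Et2O/CH2Cl2, −40 → −10 °C; cold water work-up
Reagents that add atoms: magnesium bromide diethyl etherate, CCOCC.[Mg+2].[Br-].[Br-]
Why: Lewis-acid-assisted opening of a trisubstituted epoxide by bromide is a borderline SN2 process at the carbon that best carries positive charge (as in the HBr opening of 1-methylcyclohexene oxide), so bromide should enter at the tertiary carbon with inversion and give the anti bromohydrin, while the carbinol carbon keeps its oxygen and configuration.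

**Step 7**
Reactants: 11 (2S,3S,5Z,7E)-2,8-dibromo-1-chloro-2,6-dimethylocta-5,7-dien-3-ol
Product: 12 (2S,3S,5S)-2-[(E)-2-bromoethenyl]-5-[(2S)-2-bromo-1-chloropropan-2-yl]-3-chloro-2-methyloxolane
Conditions: NCS (1.1 equiv), (CF3)2CHOH/CH2Cl2 (1:4), −20 → 0 °C
Reagents that add atoms: N-chlorosuccinimide, O=C1CCC(=O)N1Cl
Why: NCS, activated by hydrogen bonding to hexafluoroisopropanol, should transfer a chlorenium ion to the CH terminus (chain C5) of the electron-rich trisubstituted alkene of the bromodiene, which builds positive charge at the tertiary, allylic chain C6, and the homoallylic hydroxyl captures this carbon from the opposite face in an overall anti addition. The closest known reaction type is the halo-etherification of homoallylic alcohols (iodo, bromo and chloro variants), here applied to a 1-bromo-1,3-diene. The oxolane closes in the 5-endo-trig mode, which is open to onium-activated alkenes; attack at chain C5 would need a four-membered ring and attack at the bromine-bearing diene terminus a seven-membered ring. Oxolane C2 is set by anti addition across the (Z)-alkene, which puts chlorine cis to the bromovinyl group and trans to methyl. Oxolane C3 is set by the envelope transition state in which the large side chain on the carbinol carbon is pseudo-equatorial, which puts chlorine cis to that side chain, as in the all-cis 3-iodooxolanes formed from (Z)-homoallylic alcohols. The step needs Markovnikov regioselectivity (secured by the methyl and vinyl groups on chain C6), chemoselectivity for the diene over the carbinol and the bromoalkene (low temperature, no base, so the bromohydrin does not revert to the epoxide) and anti stereospecificity (non-nucleophilic medium, so ring closure stays coupled to chlorenium transfer).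

**Compound list**

1 | (Z)-3-methylpent-2-en-4-yn-1-ol | OC/C=C(/C)C#C | starting material
2 | chlorozirconocene alkoxide of (2Z,4E)-5-(chlorozirconocenyl)-3-methylpenta-2,4-dien-1-ol, Cp2Zr(Cl)–O–CH2–CH=C(CH3)–CH=CH–Zr(Cl)Cp2 | Cl[Zr](C1C=CC=C1)(C1C=CC=C1)OC/C=C(/C)\C=C\[Zr](Cl)(C1C=CC=C1)C1C=CC=C1 | intermediate
3 | (2Z,4E)-5-bromo-3-methylpenta-2,4-dien-1-ol | OC/C=C(/C)\C=C\Br | intermediate
4 | (1E,3Z)-1-bromo-5-chloro-3-methylpenta-1,3-diene | ClC/C=C(/C)\C=C\Br | intermediate
5 | prop-2-yn-1-ol (propargyl alcohol) | OCC#C | starting material
6 | (E)-3-(dimethylalumanyl)-2-methylprop-2-en-1-yl dimethylaluminium alkoxide (Al cis to methyl) | C[Al](C)OC/C(C)=C/[Al](C)C | intermediate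
7 | (2E,5Z,7E)-8-bromo-2,6-dimethylocta-2,5,7-trien-1-ol | OC/C(C)=C/C/C=C(/C)\C=C\Br | intermediate
8 | [(2S,3S)-3-[(2Z,4E)-5-bromo-3-methylpenta-2,4-dien-1-yl]-2-methyloxiran-2-yl]methanol | OC[C@]1(C)O[C@H]1C/C=C(/C)\C=C\Br | intermediate
9 | (2R,3S)-3-[(2Z,4E)-5-bromo-3-methylpenta-2,4-dien-1-yl]-2-(chloromethyl)-2-methyloxirane | ClC[C@]1(C)O[C@H]1C/C=C(/C)\C=C\Br | intermediate
10 | bromomagnesium (2S,3S,5Z,7E)-2,8-dibromo-1-chloro-2,6-dimethylocta-5,7-dien-3-olate | C[C@@](Br)(CCl)[C@@H](O[Mg]Br)C/C=C(/C)\C=C\Br | intermediate
11 | (2S,3S,5Z,7E)-2,8-dibromo-1-chloro-2,6-dimethylocta-5,7-dien-3-ol | C[C@@](Br)(CCl)[C@@H](O)C/C=C(/C)\C=C\Br | intermediate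
12 | (2S,3S,5S)-2-[(E)-2-bromoethenyl]-5-[(2S)-2-bromo-1-chloropropan-2-yl]-3-chloro-2-methyloxolane | C[C@@](Br)(CCl)[C@@H]1C[C@H](Cl)[C@](C)(/C=C/Br)O1 | target

**Step count**

Total steps: 7. Longest linear sequence: 7 steps (1 → 3 → 4 → 7 → 8 → 9 → 11 → 12); propargyl alcohol 5 enters in step 3 without earlier steps.

**Steps most likely to fail, with fallbacks**

Step 6. The chloromethyl group withdraws electron density from the tertiary epoxide carbon, so bromide may be delivered to the secondary carbon instead; chlorine participation or a Lewis-acid-induced hydride shift are further ways in which the step can go wrong. The fallback sets out from 9 and comes back at 11, and it turns that same bias to use. Epoxide 9 would be opened on purpose at the secondary carbon under SN2 conditions with Li2NiBr4 in THF at 0 °C, which should give, with inversion at C3, the regioisomeric bromohydrin (2S,3R,5Z,7E)-3,8-dibromo-1-chloro-2,6-dimethylocta-5,7-dien-2-ol F1. In anhydrous formic acid at 0 °C the tertiary hydroxyl of F1 should ionise with participation of the anti bromine, which bridges to C2 as a bromonium ion. Formate would then open the bridged ion at C3; attack at C2 only returns a tertiary ester that ionises again, so the material should funnel to the secondary formate (2S,3S,5Z,7E)-2,8-dibromo-1-chloro-2,6-dimethylocta-5,7-dien-3-yl formate F2. The net result is inversion at C2 and double inversion at C3, which is the configuration of 11. Methanolysis (MeOH, cat. p-TsOH, 0 °C) would then give 11.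

Step 7. The ring closure may lose its anti stereospecificity if a free allylic cation forms, the chlorenium ion may be delivered to the wrong alkene face relative to the carbinol centre, or the carbinol may be oxidised. The fallback sets out from 11 and comes back at 12, and it separates C–O bond formation from chlorination. A reagent-controlled Shi epoxidation of the trisubstituted diene alkene would be used, with the enantiomer of the fructose-derived ketone (1,2:4,5-di-O-isopropylidene-erythro-2,3-hexodiulo-2,6-pyranose) that the spiro transition-state model assigns to the required face, KHSO5, pH 8, 0 °C. This should give the vinyl epoxide (2S,3S)-3-bromo-1-[(2S,3R)-3-[(E)-2-bromoethenyl]-3-methyloxiran-2-yl]-4-chloro-3-methylbutan-2-ol F3. Acid catalysis (camphorsulfonic acid, CH2Cl2, 0 °C) should then open the epoxide in the 5-endo mode at the tertiary allylic carbon with clean inversion, giving the hydroxy-oxolane (2S,3S,5S)-2-[(E)-2-bromoethenyl]-5-[(2S)-2-bromo-1-chloropropan-2-yl]-2-methyloxolan-3-ol F4. Its hydroxyl already occupies the position of the chlorine, so a stereoretentive chlorination (SOCl2 to the chlorosulfite, then TiCl4 as catalyst, CH2Cl2, 0 °C) would give 12.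

Step 3. The (Z)-alkene may isomerise through the π-allylpalladium intermediate, zerovalent palladium may also insert into the alkenyl C–Br bond, and methyl may be transferred from aluminium instead of the alkenyl group. The fallback sets out from 5 and comes back at 7, and it avoids palladium and π-allyl intermediates. Zirconium-catalysed methylalumination of 5 followed by iodinolysis (I2, THF, −30 °C) would give (E)-3-iodo-2-methylprop-2-en-1-ol F5. Silylation (TBSCl, imidazole) would give tert-butyl{[(E)-3-iodo-2-methylprop-2-en-1-yl]oxy}dimethylsilane F6. Iodine–lithium exchange (t-BuLi, Et2O, −78 °C), transmetalation with MgBr2·OEt2 and a copper-catalysed (Li2CuCl4) SN2 alkylation of the alkenyl Grignard reagent with chloride 4 at −40 °C should give {[(2E,5Z,7E)-8-bromo-2,6-dimethylocta-2,5,7-trien-1-yl]oxy}(tert-butyl)dimethylsilane F7. Desilylation with Bu4NF would then give 7.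

**Further compounds**

F1 | step 6 | (2S,3R,5Z,7E)-3,8-dibromo-1-chloro-2,6-dimethylocta-5,7-dien-2-ol | ClC[C@](C)(O)[C@H](Br)C/C=C(/C)\C=C\Br
F2 | step 6 | (2S,3S,5Z,7E)-2,8-dibromo-1-chloro-2,6-dimethylocta-5,7-dien-3-yl formate | C[C@@](Br)(CCl)[C@@H](OC=O)C/C=C(/C)\C=C\Br
F3 | step 7 | (2S,3S)-3-bromo-1-[(2S,3R)-3-[(E)-2-bromoethenyl]-3-methyloxiran-2-yl]-4-chloro-3-methylbutan-2-ol | C[C@@](Br)(CCl)[C@@H](O)C[C@@H]1O[C@]1(C)/C=C/Br
F4 | step 7 | (2S,3S,5S)-2-[(E)-2-bromoethenyl]-5-[(2S)-2-bromo-1-chloropropan-2-yl]-2-methyloxolan-3-ol | C[C@@](Br)(CCl)[C@@H]1C[C@H](O)[C@](C)(/C=C/Br)O1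
F5 | step 3 | (E)-3-iodo-2-methylprop-2-en-1-ol | OC/C(C)=C/I
F6 | step 3 | tert-butyl{[(E)-3-iodo-2-methylprop-2-en-1-yl]oxy}dimethylsilane | CC(C)(C)[Si](C)(C)OC/C(C)=C/I
F7 | step 3 | {[(2E,5Z,7E)-8-bromo-2,6-dimethylocta-2,5,7-trien-1-yl]oxy}(tert-butyl)dimethylsilane | CC(C)(C)[Si](C)(C)OC/C(C)=C/C/C=C(/C)\C=C\Br
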